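**Strategy.** The route rests on one gold-catalysed enyne bicyclization of an acyclic chain (eudesmane numbering). The target's C8 ketone lies β to the quaternary C10, C5–H is trans to the C10 methyl, and the C3/C4 cis-diol can come from a ring A alkene. A but-2-ynyl terminus (C15–C4≡C3), the E-alkene C5=C10 and a 1,3-bis(silyloxy)diene (C9=C8–C7=C11) are therefore placed on one chain. Alkyne activation forms C4–C5 and C9–C10, closes rings A and B at once, and sets C5 and C10 by anti addition across the alkene under catalyst control. It leaves the Δ3 alkene, C8 as an enol ether and C11 as an ester.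

Key step: step 8

Remark 1: eudesmane numbering is used throughout (C1–C10 ring carbons, C5 and C10 at the ring fusion, C14 = methyl on C10, C15 = methyl on C4, C11–C13 = hydroxyisopropyl carbons); α is the face opposite to the C10 methyl; TBS = tert-butyldimethylsilyl.
Remark 2: the ligand enantiomer that furnishes the (5R,10R) series is the one used in step 8.

Step 1
Reactants: 1 pent-3-yn-1-ol
Product: 2 5-bromopent-2-yne
Conditions: CBr4, PPh3, CH2Cl2, 0 °C
Reagents that add atoms: carbon tetrabromide, BrC(Br)(Br)Br
Why: The Appel reaction should convert the primary alcohol into the bromide under neutral conditions that leave the internal alkyne untouched; no stereocenter is formed.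

Step 2
Reactants: 2 5-bromopent-2-yne; 3 ethyl but-2-ynoate
Product: 5 ethyl (E)-3-methyloct-2-en-6-ynoate, via pent-3-ynylmagnesium bromide 4 (not isolated)
Conditions: Mg, THF; CuBr·SMe2 (10 mol%), 3, THF, −78 °C; MeOH, −78 °C
Reagents that add atoms: none
Why: Copper-catalysed syn-carbometalation (conjugate addition) of the Grignard reagent across the ynoate, with protonation at −78 °C, should place the pentynyl group and the new hydrogen on the same side, which fixes the E geometry of the later C5=C10 alkene; no stereocenter is formed.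

Step 3
Reactants: 5 ethyl (E)-3-methyloct-2-en-6-ynoate
Product: 6 (E)-3-methyloct-2-en-6-yn-1-ol
Conditions: i-Bu2AlH (2.2 equiv), CH2Cl2, −78 °C; aq. Rochelle salt
Reagents that add atoms: none
Why: Hydride reduction of the enoate with i-Bu2AlH at low temperature should give the allylic alcohol by 1,2-reduction without touching the alkyne or the alkene geometry; no stereocenter is formed.

Step 4
Reactants: 6 (E)-3-methyloct-2-en-6-yn-1-ol
Product: 7 (E)-1-bromo-3-methyloct-2-en-6-yne
Conditions: CBr4, PPh3, CH2Cl2, 0 °C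
Reagents that add atoms: carbon tetrabromide, BrC(Br)(Br)Br
Why: The Appel reaction on a primary allylic alcohol should give the primary bromide without allylic transposition or loss of the E geometry; no stereocenter is formed.

Step 5
Reactants: 7 (E)-1-bromo-3-methyloct-2-en-6-yne; 8 methyl acetoacetate
Product: 10 methyl (E)-2-acetyl-5-methyldec-4-en-8-ynoate, via sodium enolate of methyl acetoacetate 9 (not isolated)
Conditions: NaH, 8 (1.5 equiv), THF, 0 °C; then 7, 0 °C → rt
Reagents that add atoms: none
Why: The acetoacetic ester alkylation (SN2 at the primary allylic bromide) should join C6 to C7; the new C7 center is formed racemic and is of no consequence because it becomes sp2 in step 6.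

Step 6
Reactants: 10 methyl (E)-2-acetyl-5-methyldec-4-en-8-ynoate
Product: 11 methyl 3-(TBS-oxy)-2-[(E)-3-methyloct-2-en-6-yn-1-yl]but-2-enoate
Conditions: TBSOTf, Et3N, CH2Cl2, 0 °C
Reagents that add atoms: tert-butyldimethylsilyl triflate, CC(C)(C)[Si](C)(C)OS(=O)(=O)C(F)(F)F
Why: Soft enolization and O-silylation of the β-keto ester should give the conjugated silyl enol ether (C8–O–Si, C7=C8), which removes the C7 stereocenter; no stereocenter is formed.

Step 7
Reactants: 11 methyl 3-(TBS-oxy)-2-[(E)-3-methyloct-2-en-6-yn-1-yl]but-2-enoate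
Product: 13 1-methoxy-1,3-bis(TBS-oxy)-2-[(E)-3-methyloct-2-en-6-yn-1-yl]buta-1,3-diene, via lithium dienolate of the ester 12 (not isolated)
Conditions: LiN(iPr)2, THF, −78 °C; TBSCl, DMPU, −78 °C → 0 °C
Reagents that add atoms: tert-butyldimethylsilyl chloride, CC(C)(C)[Si](C)(C)Cl
Why: Vinylogous (γ) deprotonation of the β-silyloxy enoate at the C9 methyl, followed by O-silylation of the dienolate, should give the 1,3-bis(silyloxy)diene whose terminal carbon C9 is the nucleophile of the key step; no stereocenter is formed.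

Step 8
Reactants: 13 1-methoxy-1,3-bis(TBS-oxy)-2-[(E)-3-methyloct-2-en-6-yn-1-yl]buta-1,3-diene
Product: 14 methyl (4aR,8aR)-3-(TBS-oxy)-4a,8-dimethyl-1,4,4a,5,6,8a-hexahydronaphthalene-2-carboxylate
Conditions: DTBM-MeO-BIPHEP(AuCl)2 (3 mol%, enantiomer chosen for the 4aR,8aR configuration), AgSbF6 (3 mol%), i-PrOH (1.1 equiv), 4 Å MS, m-xylene, −20 °C → rt; Et3N quench
Reagents that add atoms: none
Why: The cationic gold phosphine complex binds the C3≡C4 alkyne, C5 of the E-alkene attacks C4 anti to gold to give a C3–Au vinyl species and a tertiary cation at C10, the diene terminus C9 captures that cation, the silyl group on the ester oxygen of the resulting silyloxycarbenium ion passes to i-PrOH, and the proton set free cleaves the C3–Au bond. The closest known reaction type is the gold-catalysed enantioselective alkyne-initiated polycyclization of 1,5-enynes with an E-trisubstituted alkene, combined with the capture of tertiary cations by enol silanes that is standard in cation–olefin cyclizations. Ring A closes in the 6-endo-dig mode at the alkyne and ring B by 6-endo attack of the enol silane carbon on C10, both through one chair–chair array. C5 and C10 are created together: antiperiplanar addition of C4 and C9 across the E-alkene fixes their trans relationship (5α-H, 10β-methyl), and the chiral bisphosphine on gold selects the alkene face and hence the absolute configuration, the substrate itself having no stereocenter. The step needs 6-endo-dig over 5-exo-dig attack, which the Markovnikov polarization towards the tertiary C10 cation and the two-carbon tether secure, and C–C termination at C9 over loss of the enol silane, which the robust TBS groups and one equivalent of a hindered alcohol as the only proton source secure (C7 would have to close a four-membered ring). The product carries the Δ3 alkene with its C4 methyl, the C8 oxygen as an enol ether and C11 as an ester in one operation.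

Step 9
Reactants: 14 methyl (4aR,8aR)-3-(TBS-oxy)-4a,8-dimethyl-1,4,4a,5,6,8a-hexahydronaphthalene-2-carboxylate
Product: 16 2-[(4aR,8aR)-3-(TBS-oxy)-4a,8-dimethyl-1,4,4a,5,6,8a-hexahydronaphthalen-2-yl]propan-2-ol, via 1-[(4aR,8aR)-3-(TBS-oxy)-4a,8-dimethyl-hexahydronaphthalen-2-yl]ethanone 15 (not isolated)
Conditions: MeLi (4 equiv), CeCl3 (4 equiv), THF, −78 °C → 0 °C; aq. NH4Cl, 0 °C
Reagents that add atoms: methyllithium, [Li]C
Why: Double 1,2-addition of the methylcerium reagent to the ester should turn C11 into the tertiary carbinol while the ketone stays masked as its enol ether, the weakly basic cerium reagent avoiding γ-deprotonation at C9; no stereocenter is formed.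

Step 10
Reactants: 16 2-[(4aR,8aR)-3-(TBS-oxy)-4a,8-dimethyl-1,4,4a,5,6,8a-hexahydronaphthalen-2-yl]propan-2-ol
Product: 17 (4aR,8aR)-3-(2-hydroxypropan-2-yl)-5,8a-dimethyl-4a,7,8,8a-tetrahydronaphthalen-2(1H)-one (11-hydroxyeudesma-3,6-dien-8-one)
Conditions: Pd(OAc)2 (1.1 equiv), 2,6-lutidine, MeCN, rt
Reagents that add atoms: none
Why: In the Saegusa–Ito oxidation, palladation of the silyl enol ether at C7 and β-hydride elimination, possible only towards C6 because C11 bears no hydrogen, should give the C6=C7 enone, with lutidine buffering the acetic acid that could ionize the tertiary carbinol; no stereocenter is formed and C5 is untouched.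

Step 11
Reactants: 17 (4aR,8aR)-3-(2-hydroxypropan-2-yl)-5,8a-dimethyl-4a,7,8,8a-tetrahydronaphthalen-2(1H)-one
Product: 18 (4aR,5S,6R,8aR)-5,6-dihydroxy-3-(2-hydroxypropan-2-yl)-5,8a-dimethyl-4a,5,6,7,8,8a-hexahydronaphthalen-2(1H)-one (3α,4α,11-trihydroxyeudesm-6-en-8-one)
Conditions: OsO4 (2 mol%), NMO, acetone/H2O, 0 °C → rt
Reagents that add atoms: osmium tetroxide, O=[Os](=O)(=O)=O; N-methylmorpholine N-oxide, C[N+]1([O-])CCOCC1; water, O
Why: Catalytic syn-dihydroxylation (Upjohn conditions) should take place only at the electron-rich Δ3 alkene and from the α face, anti to the axial C10 methyl, which sets C3 (α-OH) and C4 (α-OH, β-methyl) together; the electron-poor, hindered enone is left alone.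

Step 12
Reactants: 19 (E)-2-methylbut-2-en-1-ol
Product: 20 [(2R,3R)-2,3-dimethyloxiran-2-yl]methanol
Conditions: Ti(OiPr)4 (10 mol%), D-(−)-diethyl tartrate (12 mol%), t-BuOOH, 4 Å MS, CH2Cl2, −20 °C
Reagents that add atoms: tert-butyl hydroperoxide, CC(C)(C)OO
Why: The Sharpless asymmetric epoxidation with the D-(−)-tartrate should deliver oxygen to the face of the E-allylic alcohol that gives the (2R,3R)-epoxide, both stereocenters being set by the titanium tartrate catalyst and the methyl groups staying cis.

Step 13
Reactants: 20 [(2R,3R)-2,3-dimethyloxiran-2-yl]methanol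
Product: 22 (2S,3R)-2,3-dimethyloxirane-2-carboxylic acid, via (2S,3R)-2,3-dimethyloxirane-2-carbaldehyde 21 (not isolated)
Conditions: RuCl3·xH2O (2 mol%), NaIO4, MeCN/CCl4/H2O, rt
Reagents that add atoms: sodium periodate, [Na+].[O-]I(=O)(=O)=O; water, O
Why: Ruthenium tetroxide generated in the flask should oxidize the primary alcohol through the aldehyde to the glycidic acid without opening the epoxide; no stereocenter is touched, and the C2 descriptor changes only because of the new priority order.

Step 14
Reactants: 18 (4aR,5S,6R,8aR)-5,6-dihydroxy-3-(2-hydroxypropan-2-yl)-5,8a-dimethyl-4a,5,6,7,8,8a-hexahydronaphthalen-2(1H)-one; 22 (2S,3R)-2,3-dimethyloxirane-2-carboxylic acid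
Product: 24 (1S,2R,4aR,8aR)-1-hydroxy-7-(2-hydroxypropan-2-yl)-1,4a-dimethyl-6-oxo-1,2,3,4,4a,5,6,8a-octahydronaphthalen-2-yl (2S,3R)-2,3-dimethyloxirane-2-carboxylate, via (2S,3R)-2,3-dimethyloxirane-2-carboxylic 2,4,6-trichlorobenzoic anhydride 23 (not isolated)
Conditions: 2,4,6-Cl3C6H2COCl, Et3N, THF, 0 °C; then 18, DMAP, toluene, rt
Reagents that add atoms: none
Why: In the Yamaguchi esterification the mixed anhydride should acylate only the secondary 3α-hydroxyl, the tertiary hydroxyls at C4 and C11 being inert, and the mild base should leave the epoxide and all stereocenters unchanged.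

**Compound list**

1 | pent-3-yn-1-ol | CC#CCCO | starting material
2 | 5-bromopent-2-yne | CC#CCCBr | intermediate
3 | ethyl but-2-ynoate | CC#CC(=O)OCC | starting material
4 | pent-3-ynylmagnesium bromide | CC#CCC[Mg]Br | intermediate (not isolated)
5 | ethyl (E)-3-methyloct-2-en-6-ynoate | CC#CCC/C(C)=C/C(=O)OCC | intermediate
6 | (E)-3-methyloct-2-en-6-yn-1-ol | CC#CCC/C(C)=C/CO | intermediate
7 | (E)-1-bromo-3-methyloct-2-en-6-yne | CC#CCC/C(C)=C/CBr | intermediate
8 | methyl acetoacetate (methyl 3-oxobutanoate) | CC(=O)CC(=O)OC | starting material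
9 | sodium enolate of methyl acetoacetate | [Na+].COC(=O)C=C(C)[O-] | intermediate (not isolated)
10 | methyl (E)-2-acetyl-5-methyldec-4-en-8-ynoate (racemic at C2) | CC#CCC/C(C)=C/CC(C(C)=O)C(=O)OC | intermediate
11 | methyl 3-[(tert-butyldimethylsilyl)oxy]-2-[(E)-3-methyloct-2-en-6-yn-1-yl]but-2-enoate (enol ether E/Z mixture) | CC#CCC/C(C)=C/CC(C(=O)OC)=C(C)O[Si](C)(C)C(C)(C)C | intermediate
12 | lithium dienolate of 11 (lithium 1-methoxy-3-(TBS-oxy)-2-[(E)-3-methyloct-2-en-6-yn-1-yl]buta-1,3-dien-1-olate) | [Li+].COC([O-])=C(C/C=C(\C)CCC#CC)C(=C)O[Si](C)(C)C(C)(C)C | intermediate (not isolated)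
13 | 1-methoxy-1,3-bis[(tert-butyldimethylsilyl)oxy]-2-[(E)-3-methyloct-2-en-6-yn-1-yl]buta-1,3-diene | CC#CCC/C(C)=C/CC(=C(OC)O[Si](C)(C)C(C)(C)C)C(=C)O[Si](C)(C)C(C)(C)C | intermediate
14 | methyl (4aR,8aR)-3-[(tert-butyldimethylsilyl)oxy]-4a,8-dimethyl-1,4,4a,5,6,8a-hexahydronaphthalene-2-carboxylate (5α-H, 10β-methyl, Δ3, C8 enol ether) | CC1=CCC[C@]2(C)CC(O[Si](C)(C)C(C)(C)C)=C(C(=O)OC)C[C@@H]12 | intermediate
15 | 1-[(4aR,8aR)-3-[(tert-butyldimethylsilyl)oxy]-4a,8-dimethyl-1,4,4a,5,6,8a-hexahydronaphthalen-2-yl]ethan-1-one | CC1=CCC[C@]2(C)CC(O[Si](C)(C)C(C)(C)C)=C(C(C)=O)C[C@@H]12 | intermediate (not isolated)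
16 | 2-[(4aR,8aR)-3-[(tert-butyldimethylsilyl)oxy]-4a,8-dimethyl-1,4,4a,5,6,8a-hexahydronaphthalen-2-yl]propan-2-ol | CC1=CCC[C@]2(C)CC(O[Si](C)(C)C(C)(C)C)=C(C(C)(C)O)C[C@@H]12 | intermediate
17 | (4aR,8aR)-3-(2-hydroxypropan-2-yl)-5,8a-dimethyl-4a,7,8,8a-tetrahydronaphthalen-2(1H)-one (11-hydroxy-5αH-eudesma-3,6-dien-8-one) | CC1=CCC[C@]2(C)CC(=O)C(C(C)(C)O)=C[C@@H]12 | intermediate
18 | (4aR,5S,6R,8aR)-5,6-dihydroxy-3-(2-hydroxypropan-2-yl)-5,8a-dimethyl-4a,5,6,7,8,8a-hexahydronaphthalen-2(1H)-one (3α,4α,11-trihydroxy-5αH-eudesm-6-en-8-one) | O[C@@H]1CC[C@]2(C)CC(=O)C(C(C)(C)O)=C[C@H]2[C@]1(C)O | intermediate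
19 | (E)-2-methylbut-2-en-1-ol | C/C=C(\C)CO | starting material
20 | [(2R,3R)-2,3-dimethyloxiran-2-yl]methanol | C[C@H]1O[C@]1(C)CO | intermediate
21 | (2S,3R)-2,3-dimethyloxirane-2-carbaldehyde | C[C@H]1O[C@]1(C)C=O | intermediate (not isolated)
22 | (2S,3R)-2,3-dimethyloxirane-2-carboxylic acid | C[C@H]1O[C@]1(C)C(=O)O | intermediate
23 | (2S,3R)-2,3-dimethyloxirane-2-carboxylic 2,4,6-trichlorobenzoic anhydride | C[C@H]1O[C@]1(C)C(=O)OC(=O)c1c(Cl)cc(Cl)cc1Cl | intermediate (not isolated)
24 | (1S,2R,4aR,8aR)-1-hydroxy-7-(2-hydroxypropan-2-yl)-1,4a-dimethyl-6-oxo-1,2,3,4,4a,5,6,8a-octahydronaphthalen-2-yl (2S,3R)-2,3-dimethyloxirane-2-carboxylate | C[C@H]1O[C@]1(C)C(=O)O[C@@H]1CC[C@]2(C)CC(=O)C(C(C)(C)O)=C[C@H]2[C@]1(C)O | target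

**Step count.** Total: 14 steps. Longest linear sequence: 12 steps (steps 1–11 and 14); acid 22 is made in parallel in two steps (12, 13).

**Steps most likely to fail**

Step 8. The bis-silyl dienol ether may be protodesilylated before the C10 cation is reached, the cation may be quenched without C–C bond formation, or facial discrimination by the catalyst may be poor. The fallback sets out from 7 and returns at 17, and replaces the silyl dienol ether by a protic β-keto ester terminator. Compound 7 is alkylated at the γ-carbon of the dianion of allyl acetoacetate (NaH, then n-BuLi, THF, 0 °C) to give allyl (E)-7-methyl-3-oxododec-6-en-10-ynoate F1. Under the same gold catalyst, whose enantiomer is selected for a ring fusion as in 14, the enol carbon between the two carbonyls (C9) should capture the C10 cation, the classical β-keto ester termination of cation–olefin cyclizations, and give the trans-fused allyl 5,8a-dimethyl-2-oxo-1,2,3,4,4a,7,8,8a-octahydronaphthalene-1-carboxylate F2. Its dianion (NaH, n-BuLi) should add to acetone at C7 to give allyl 3-(2-hydroxypropan-2-yl)-5,8a-dimethyl-2-oxo-1,2,3,4,4a,7,8,8a-octahydronaphthalene-1-carboxylate F3. Palladium-catalysed deallyloxycarbonylation (Pd(PPh3)4, morpholine, THF) should then give 3-(2-hydroxypropan-2-yl)-5,8a-dimethyl-3,4,4a,7,8,8a-hexahydronaphthalen-2(1H)-one F4. Dehydrogenation with IBX in DMSO, for which only C6 offers a β-hydrogen, leads back to 17.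

Step 10. Palladation of the crowded tetrasubstituted enol ether may be slow, and the acid formed may ionize the tertiary carbinol with loss of water. The fallback sets out from 16 and returns at 17, and uses selenium instead of palladium. Electrophilic selenenylation of the silyl enol ether with PhSeCl (CH2Cl2, −78 °C) should give 3-(2-hydroxypropan-2-yl)-5,8a-dimethyl-3-(phenylselanyl)-3,4,4a,7,8,8a-hexahydronaphthalen-2(1H)-one F5. Oxidation with H2O2/pyridine at 0 °C and selenoxide syn-elimination, again possible only towards C6, should give 17.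

Step 14. Acylation of the hindered axial 3α-hydroxyl by the α,α-disubstituted glycidic acid may be slow, so that the activated acid decomposes or the epoxide opens. The fallback sets out from 18 and 22 and returns at 24, and activates the nucleophile instead of relying on acyl transfer catalysis. Compound 18 and Bu2SnO (toluene, reflux, removal of water) should give the 2,2-dibutyl-1,3,2-dioxastannolane of the C3/C4 diol F6. Acid 22 and 1-chloro-N,N,2-trimethylprop-1-en-1-amine (CH2Cl2, 0 °C) should give (2S,3R)-2,3-dimethyloxirane-2-carbonyl chloride F7 under neutral conditions. F6 and F7 should then react at the secondary tin alkoxide only, to give 24.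

**Further compounds**

F1 | step 8 | allyl (E)-7-methyl-3-oxododec-6-en-10-ynoate | C=CCOC(=O)CC(=O)CC/C=C(\C)CCC#CC
F2 | step 8 | allyl 5,8a-dimethyl-2-oxo-1,2,3,4,4a,7,8,8a-octahydronaphthalene-1-carboxylate (ring fusion as in 14, C1 epimers) | CC1=CCC[C@]2(C)C(C(=O)OCC=C)C(=O)CC[C@@H]12
F3 | step 8 | allyl 3-(2-hydroxypropan-2-yl)-5,8a-dimethyl-2-oxo-1,2,3,4,4a,7,8,8a-octahydronaphthalene-1-carboxylate (ring fusion as in 14) | CC1=CCC[C@]2(C)C(C(=O)OCC=C)C(=O)C(C(C)(C)O)C[C@@H]12
F4 | step 8 | 3-(2-hydroxypropan-2-yl)-5,8a-dimethyl-3,4,4a,7,8,8a-hexahydronaphthalen-2(1H)-one (ring fusion as in 14) | CC1=CCC[C@]2(C)CC(=O)C(C(C)(C)O)C[C@@H]12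
F5 | step 10 | 3-(2-hydroxypropan-2-yl)-5,8a-dimethyl-3-(phenylselanyl)-3,4,4a,7,8,8a-hexahydronaphthalen-2(1H)-one (ring fusion as in 14) | CC1=CCC[C@]2(C)CC(=O)C([Se]c3ccccc3)(C(C)(C)O)C[C@@H]12
F6 | step 14 | 2,2-dibutyl-1,3,2-dioxastannolane of the C3/C4 diol of 18 | CCCC[Sn]3(CCCC)O[C@@H]1CC[C@]2(C)CC(=O)C(C(C)(C)O)=C[C@H]2[C@]1(C)O3
F7 | step 14 | (2S,3R)-2,3-dimethyloxirane-2-carbonyl chloride | C[C@H]1O[C@]1(C)C(Cl)=O
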